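**Strategy.** Numbering the side chain from the carbinol carbon (C1), the route rests on forming the C4–C5 bond, between the olefinic carbon that bears the hydroxymethyl group and the first CH2 of the homofarnesyl chain. The key step exploits the C4 hydroxymethyl oxygen and the trisubstituted C3=C4 alkene: they are carried as a 2-alkyn-1-ol, whose magnesium alkoxide directs a CuI-catalysed anti-carbomagnesiation by homofarnesylmagnesium bromide. One operation forges C4–C5, sets the 3E geometry and delivers the free allylic alcohol. The precursors are homofarnesyl iodide and an (R)-5-(3-furyl)-5-silyloxypent-2-yn-1-ol. The butenolide ring is carried as a 3-furyl ring and unveiled last by singlet-oxygen oxidation and NaBH4 reduction.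

Key step: step 6

Remark on the chemistry: (R)-TRIP is assumed to direct Re-face propargylation of furan-3-carbaldehyde as it does with aryl aldehydes. The sense is to be checked on 10 (MTPA esters), and the (S)-acid would be used if it proves opposite.

**Step 1**
Reactants: 1 (2E,6E)-farnesyl bromide; 2 thioanisole
Product: 5 phenyl (3E,7E)-4,8,12-trimethyltrideca-3,7,11-trien-1-yl sulfide (homofarnesyl phenyl sulfide), via (phenylthio)methyllithium 3 (not isolated), via (phenylthio)methylcopper 4 (not isolated)
Conditions: 2, n-BuLi, DABCO, THF, 0 °C; CuI, −78 °C; then 1, −78 °C → rt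
Reagents that add atoms: none
Why: The sulfur-stabilised (phenylthio)methyl copper reagent should displace the primary allylic bromide at its α-carbon (SN2 alkylation of an α-thio carbanion, the γ-carbon being fully substituted), adding one carbon and leaving the 2E,6E geometry intact.

**Step 2**
Reactants: 5 homofarnesyl phenyl sulfide
Product: 6 (3E,7E)-1-iodo-4,8,12-trimethyltrideca-3,7,11-triene (homofarnesyl iodide)
Conditions: MeI (excess), NaI, DMF, 75 °C
Reagents that add atoms: iodomethane, CI; sodium iodide, [Na+].[I-] (one iodide pool that supplies the iodine)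
Why: S-Methylation should give an alkyl(methyl)phenylsulfonium salt whose primary alkyl carbon is displaced by iodide (SN2), releasing thioanisole and leaving the three alkenes untouched.

**Step 3**
Reactants: 7 furan-3-carbaldehyde; 8 allenylboronic acid pinacol ester
Product: 10 (R)-1-(furan-3-yl)but-3-yn-1-ol, via O-pinacolboryl homopropargyl ether 9 (not isolated)
Conditions: (R)-TRIP (10 mol%), 4 Å MS, toluene, −20 °C; then aq. NaHCO3
Reagents that add atoms: none
Why: In this chiral phosphoric acid-catalysed asymmetric propargylation the acid activates the boronate in a six-membered SE2' transition state, so only the homopropargylic alcohol forms and the (R)-acid is expected to expose the Re face of the aldehyde, which sets the (R)-carbinol centre.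

**Step 4**
Reactants: 10 (R)-1-(furan-3-yl)but-3-yn-1-ol
Product: 11 (R)-triethyl{[1-(furan-3-yl)but-3-yn-1-yl]oxy}silane
Conditions: Et3SiCl, imidazole, CH2Cl2, 0 °C → rt
Reagents that add atoms: chlorotriethylsilane, CC[Si](Cl)(CC)CC
Why: Standard silylation of a secondary alcohol blocks the oxygen that could otherwise act as a second, opposing directing group in step 6, and the triethylsilyl ether is later removed by dilute acid.

**Step 5**
Reactants: 11 (R)-triethyl{[1-(furan-3-yl)but-3-yn-1-yl]oxy}silane
Product: 13 (R)-5-(furan-3-yl)-5-(triethylsilyloxy)pent-2-yn-1-ol, via lithium acetylide 12 (not isolated)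
Conditions: n-BuLi (1.05 equiv), THF, −78 °C; (CH2O)n, −78 °C → rt; then H2O
Reagents that add atoms: paraformaldehyde (as formaldehyde), C=O
Why: The terminal alkyne is far more acidic than the furan C–H bonds, so the acetylide should form selectively and add to formaldehyde (alkynylation of an aldehyde), installing the propargylic CH2OH without touching the silyl ether or the stereocentre.

**Step 6**
Reactants: 6 homofarnesyl iodide; 13 (R)-5-(furan-3-yl)-5-(triethylsilyloxy)pent-2-yn-1-ol
Product: 18 (1R,3E,7E,11E)-1-(furan-3-yl)-4-(hydroxymethyl)-8,12,16-trimethylheptadeca-3,7,11,15-tetraen-1-ol, via homofarnesyllithium 14 (not isolated), via homofarnesylmagnesium bromide 15 (not isolated), via oxamagnesole chelate 16 (not isolated), via triethylsilyl ether 17 (not isolated)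
Conditions: 6, t-BuLi (2 equiv per iodide), Et2O/pentane, −78 °C; MgBr2·OEt2, −78 → 0 °C; then 13 (pre-treated with 1 equiv MeMgBr, Et2O, 0 °C), CuI (15 mol%), −10 °C → rt; then 1 M HCl, THF, 0 °C
Reagents that add atoms: none
Why: The bromomagnesium propargylic alkoxide of 13 holds magnesium beside the triple bond, the copper-activated homofarnesyl group is delivered to the alkyne carbon proximal to the CH2O group while the distal carbon becomes C–Mg on the opposite face within the five-membered 2,5-dihydro-1,2-oxamagnesole 16, so the addition is anti and protonolysis places H cis to CH2OH and the homofarnesyl chain cis to the C2 methylene, i.e. the 3E alkene. The closest known reaction type is the CuI-catalysed alkoxide-directed anti-carbomagnesiation of 2-alkyn-1-ols with primary alkyl Grignard reagents. No ring of the target is closed; the only ring formed is the transient C–Mg–O chelate, closed by coordination of the alkoxide oxygen to the new vinyl–magnesium centre with the alkene endocyclic, and it is opened again on protonolysis. No stereocentre is created, and the remote (R)-carbinol centre is not involved. The step needs regioselectivity (C–C bond at the carbon bearing CH2O) and anti stereoselectivity; both are secured by the alkoxide chelate, and the secondary oxygen is silylated so that it cannot direct the alkyl group to the other alkyne carbon. The dilute acid quench protonates the C–Mg bond and cleaves the triethylsilyl ether in the same flask.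

**Step 7**
Reactants: 18 (1R,3E,7E,11E)-1-(furan-3-yl)-4-(hydroxymethyl)-8,12,16-trimethylheptadeca-3,7,11,15-tetraen-1-ol
Product: 20 Hippolide C, via γ-hydroxybutenolide 19 (not isolated)
Conditions: O2, hν (visible), meso-tetraphenylporphyrin (cat.), i-Pr2NEt, CH2Cl2, −78 °C; then NaBH4, EtOH, 0 °C; then 1 M HCl to pH 3
Reagents that add atoms: dioxygen, O=O
Why: Singlet oxygen should add [4+2] across the furan faster than it undergoes the ene reaction with trisubstituted alkenes at −78 °C, the hindered amine removes the less hindered endoperoxide bridgehead hydrogen remote from the side chain (Kornblum–DeLaMare-type fragmentation) so that the carbonyl forms there and the side chain sits on the β-carbon, and NaBH4 reduction of the open aldehyde form followed by acid lactonisation gives the 4-substituted furan-2(5H)-one.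

**Compound list**
1 | (2E,6E)-farnesyl bromide | CC(C)=CCC/C(C)=C/CC/C(C)=C/CBr | starting material
2 | thioanisole | CSc1ccccc1 | starting material
3 | (phenylthio)methyllithium | [Li]CSc1ccccc1 | intermediate
4 | (phenylthio)methylcopper | [Cu]CSc1ccccc1 | intermediate
5 | phenyl (3E,7E)-4,8,12-trimethyltrideca-3,7,11-trien-1-yl sulfide | CC(C)=CCC/C(C)=C/CC/C(C)=C/CCSc1ccccc1 | intermediate
6 | (3E,7E)-1-iodo-4,8,12-trimethyltrideca-3,7,11-triene (homofarnesyl iodide) | CC(C)=CCC/C(C)=C/CC/C(C)=C/CCI | intermediate
7 | furan-3-carbaldehyde | O=Cc1ccoc1 | starting material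
8 | allenylboronic acid pinacol ester | C=C=CB1OC(C)(C)C(C)(C)O1 | starting material
9 | (R)-2-{[1-(furan-3-yl)but-3-yn-1-yl]oxy}-4,4,5,5-tetramethyl-1,3,2-dioxaborolane | C#CC[C@@H](OB1OC(C)(C)C(C)(C)O1)c1ccoc1 | intermediate
10 | (R)-1-(furan-3-yl)but-3-yn-1-ol | C#CC[C@@H](O)c1ccoc1 | intermediate
11 | (R)-triethyl{[1-(furan-3-yl)but-3-yn-1-yl]oxy}silane | C#CC[C@@H](O[Si](CC)(CC)CC)c1ccoc1 | intermediate
12 | lithium acetylide of 11 | [Li]C#CC[C@@H](O[Si](CC)(CC)CC)c1ccoc1 | intermediate
13 | (R)-5-(furan-3-yl)-5-(triethylsilyloxy)pent-2-yn-1-ol | OCC#CC[C@@H](O[Si](CC)(CC)CC)c1ccoc1 | intermediate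
14 | homofarnesyllithium | CC(C)=CCC/C(C)=C/CC/C(C)=C/CC[Li] | intermediate
15 | homofarnesylmagnesium bromide | CC(C)=CCC/C(C)=C/CC/C(C)=C/CC[Mg]Br | intermediate
16 | 3-[(R)-2-(furan-3-yl)-2-(triethylsilyloxy)ethyl]-4-homofarnesyl-2,5-dihydro-1,2-oxamagnesole | CC(C)=CCC/C(C)=C/CC/C(C)=C/CCC1=C(C[C@@H](O[Si](CC)(CC)CC)c2ccoc2)[Mg]OC1 | intermediate
17 | (1R,3E,7E,11E)-1-(furan-3-yl)-4-(hydroxymethyl)-8,12,16-trimethyl-1-(triethylsilyloxy)heptadeca-3,7,11,15-tetraene | CC(C)=CCC/C(C)=C/CC/C(C)=C/CC/C(=C\C[C@@H](O[Si](CC)(CC)CC)c1ccoc1)CO | intermediate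
18 | (1R,3E,7E,11E)-1-(furan-3-yl)-4-(hydroxymethyl)-8,12,16-trimethylheptadeca-3,7,11,15-tetraen-1-ol | CC(C)=CCC/C(C)=C/CC/C(C)=C/CC/C(=C\C[C@@H](O)c1ccoc1)CO | intermediate
19 | 5-hydroxy-4-[(1R,3E,7E,11E)-1-hydroxy-4-(hydroxymethyl)-8,12,16-trimethylheptadeca-3,7,11,15-tetraen-1-yl]furan-2(5H)-one (both C5 epimers) | CC(C)=CCC/C(C)=C/CC/C(C)=C/CC/C(=C\C[C@@H](O)C1=CC(=O)OC1O)CO | intermediate
20 | Hippolide C, 4-[(1R,3E,7E,11E)-1-hydroxy-4-(hydroxymethyl)-8,12,16-trimethylheptadeca-3,7,11,15-tetraen-1-yl]furan-2(5H)-one | CC(C)=CCC/C(C)=C/CC/C(C)=C/CC/C(=C\C[C@@H](O)C1=CC(=O)OC1)CO | target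

**Step count.** Total: 7 steps. Longest linear sequence: 5 steps (steps 3, 4, 5, 6, 7 from furan-3-carbaldehyde); the homofarnesyl arm (steps 1, 2) joins in step 6.

**Steps most likely to fail**

Step 6. The carbometalation of the internal, γ-branched alkynol may be slow or incomplete, the alkyl group may in part be transferred to the distal alkyne carbon, and the valuable Grignard reagent may be lost by protonation. The fallback sets out from 13 (and 6) and rejoins the route at 17. Hydroxyl-directed trans-hydrostannation of 13 (Bu3SnH, [Cp*RuCl]4 cat., CH2Cl2, rt) should place tin on the alkyne carbon next to the CH2OH and hydrogen anti to it, giving (R,Z)-5-(furan-3-yl)-2-(tributylstannyl)-5-(triethylsilyloxy)pent-2-en-1-ol F1. I2 (CH2Cl2, 0 °C) should then give, with retention, (R,Z)-5-(furan-3-yl)-2-iodo-5-(triethylsilyloxy)pent-2-en-1-ol F2. Iodide 6 is converted by way of 14 (t-BuLi, then B-methoxy-9-BBN, Et2O/THF, −78 °C → rt) into lithium B-homofarnesyl-B-methoxy-9-borabicyclo[3.3.1]nonan-9-uide F3. B-alkyl Suzuki–Miyaura coupling of F2 with F3 (Pd(dppf)Cl2, AsPh3, Cs2CO3, DMF/H2O, rt) should give 17 with retention of the alkene geometry, and the acid treatment of step 6 then gives 18.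

Step 7. Singlet oxygen may also attack the four trisubstituted side-chain alkenes by the ene pathway, and the endoperoxide fragmentation may lose regiocontrol. The fallback sets out from 13 and rejoins at 20; it oxidises the furan before the polyene is present. Photooxygenation of 13 under the conditions of step 7 should give 5-hydroxy-4-[(R)-5-hydroxy-1-(triethylsilyloxy)pent-3-yn-1-yl]furan-2(5H)-one F4. NaBH4 (EtOH, 0 °C) followed by aq. citric acid should give (R)-4-[5-hydroxy-1-(triethylsilyloxy)pent-3-yn-1-yl]furan-2(5H)-one F5. Because a butenolide does not tolerate a Grignard reagent, the chain is then attached by cross-coupling: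
- trans-hydrostannation as above to (R,Z)-4-[5-hydroxy-4-(tributylstannyl)-1-(triethylsilyloxy)pent-3-en-1-yl]furan-2(5H)-one F6;
- I2 to (R,Z)-4-[5-hydroxy-4-iodo-1-(triethylsilyloxy)pent-3-en-1-yl]furan-2(5H)-one F7;
- B-alkyl Suzuki–Miyaura coupling with the borate F3 (prepared as in the first fallback) to Hippolide C triethylsilyl ether F8;
- 1 M HCl, THF/MeOH, 0 °C, to 20.

Step 3. Enantioface discrimination may be insufficient for the heteroaryl aldehyde. The fallback sets out from 7 and rejoins at 10; it replaces asymmetric catalysis by resolution. Barbier propargylation of 7 (propargyl bromide, Zn, THF/aq. NH4Cl) should give racemic 1-(furan-3-yl)but-3-yn-1-ol F9. Lipase-catalysed acylation (Burkholderia cepacia lipase, vinyl acetate, hexane, rt) is expected, by the empirical size rule for secondary alcohols with the furyl ring as the large group, to acetylate the (R)-enantiomer and give (R)-1-(furan-3-yl)but-3-yn-1-yl acetate F10, which is separated from the unreacted (S)-alcohol. Methanolysis (K2CO3, MeOH, 0 °C) then gives 10.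

**Further compounds**
F1 | step 6 | (R,Z)-5-(furan-3-yl)-2-(tributylstannyl)-5-(triethylsilyloxy)pent-2-en-1-ol | OC/C(=C/C[C@@H](O[Si](CC)(CC)CC)c1ccoc1)[Sn](CCCC)(CCCC)CCCC
F2 | step 6 | (R,Z)-5-(furan-3-yl)-2-iodo-5-(triethylsilyloxy)pent-2-en-1-ol | OC/C(I)=C/C[C@@H](O[Si](CC)(CC)CC)c1ccoc1
F3 | step 6 | lithium B-homofarnesyl-B-methoxy-9-borabicyclo[3.3.1]nonan-9-uide | [Li+].CO[B-]1(CC/C=C(\C)CC/C=C(\C)CCC=C(C)C)C2CCCC1CCC2
F4 | step 7 | 5-hydroxy-4-[(R)-5-hydroxy-1-(triethylsilyloxy)pent-3-yn-1-yl]furan-2(5H)-one | OCC#CC[C@@H](O[Si](CC)(CC)CC)C1=CC(=O)OC1O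
F5 | step 7 | (R)-4-[5-hydroxy-1-(triethylsilyloxy)pent-3-yn-1-yl]furan-2(5H)-one | OCC#CC[C@@H](O[Si](CC)(CC)CC)C1=CC(=O)OC1
F6 | step 7 | (R,Z)-4-[5-hydroxy-4-(tributylstannyl)-1-(triethylsilyloxy)pent-3-en-1-yl]furan-2(5H)-one | OC/C(=C/C[C@@H](O[Si](CC)(CC)CC)C1=CC(=O)OC1)[Sn](CCCC)(CCCC)CCCC
F7 | step 7 | (R,Z)-4-[5-hydroxy-4-iodo-1-(triethylsilyloxy)pent-3-en-1-yl]furan-2(5H)-one | OC/C(I)=C/C[C@@H](O[Si](CC)(CC)CC)C1=CC(=O)OC1
F8 | step 7 | Hippolide C triethylsilyl ether | CC(C)=CCC/C(C)=C/CC/C(C)=C/CC/C(=C\C[C@@H](O[Si](CC)(CC)CC)C1=CC(=O)OC1)CO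
F9 | step 3 | racemic 1-(furan-3-yl)but-3-yn-1-ol | C#CCC(O)c1ccoc1
F10 | step 3 | (R)-1-(furan-3-yl)but-3-yn-1-yl acetate | C#CC[C@@H](OC(C)=O)c1ccoc1
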